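## Retrosynthetic overview

1. The target is a 5,5'-linked biaryl (rings B and C) carrying two oxolanes of the same configuration. Each CH2OH comes from a CO2H (BH3), each CO2H/ArCH2 pair from hydrogenolysis of a γ-aryl lactone, and each lactone from Baeyer–Villiger oxidation of a cyclobutanone.
2. Feature used: in each oxolane (O1, C2 aryl, C3 CH2OH, C4 OH and CH2Ar, C5) the exocyclic carbons on C3 and C4 are cis on neighbouring ring carbons and trans to the C2 aryl, with the C4 oxygen on the aryl face. This is the pattern left by a two-carbon arylketene unit laid across a C3=C4 enol ether and later cut between its two carbons.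
3. Key disconnection, used twice: cyclobutanone to arylketene plus (2S)-2-aryl-4-(benzyloxy)-2,5-dihydrofuran. First the ring A ketene adds to the biaryl dihydrofuran 13; then the ring C ketene, unmasked from a silyloxyethyl handle, adds to the ring D dihydrofuran 27.
4. Each dihydrofuran comes from ring-closing metathesis, preceded by ester methylenation, O-alkylation with benzyl bromoacetate and enantioselective vinylation of an aldehyde. The unsymmetrical biaryl aldehyde comes from Suzuki coupling of two halves made from 5-bromovanillin, which avoids desymmetrising a symmetrical dialdehyde.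
5. Ring order: oxolane 1 (as dihydrofuran), cyclobutane 1, lactone 1; then oxolane 2 (made separately), cyclobutane 2, lactone 2; both lactones are opened at the end.

Key step: step 13

Abbreviations: Ar = 4-(benzyloxy)-3-methoxyphenyl; ArBC = 4-(benzyloxy)-3-[2-(benzyloxy)-5-(2-{[tert-butyl(dimethyl)silyl]oxy}ethyl)-3-methoxyphenyl]-5-methoxyphenyl (ring B carrying ring C); oxolane atoms are numbered O1, C2 (aryl), C3, C4 (oxygen-bearing), C5.

Assumption: the vinylzinc additions are taken to follow the facial sense of dialkylzinc additions with the same ligand (Si-face attack); the aryl-bearing carbon of each four-membered ring and lactone is formed without control and is written without configuration, since it ends as a CH2 group.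

## Route

Step 1
Reactants: 1 5-bromovanillin (3-bromo-4-hydroxy-5-methoxybenzaldehyde)
Product: 2 4-(benzyloxy)-3-bromo-5-methoxybenzaldehyde
Conditions: BnBr, K2CO3, DMF, 60 °C
Reagents that add atoms: benzyl bromide, BrCc1ccccc1
Why: Williamson ether synthesis, in which the phenoxide formed with K2CO3 displaces bromide from benzyl bromide while the aldehyde and the aryl bromide do not react.

Step 2
Reactants: 2 4-(benzyloxy)-3-bromo-5-methoxybenzaldehyde
Product: 3 2-(benzyloxy)-1-bromo-5-ethenyl-3-methoxybenzene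
Conditions: Ph3PCH3Br, KOtBu, THF, 0 °C to rt
Reagents that add atoms: methyltriphenylphosphonium bromide, C[P+](c1ccccc1)(c1ccccc1)c1ccccc1.[Br-]
Why: Wittig methylenation, in which the unstabilised ylide converts the aromatic aldehyde into the styrene without touching the aryl bromide or the benzyl ether.

Step 3
Reactants: 3 2-(benzyloxy)-1-bromo-5-ethenyl-3-methoxybenzene
Product: 5 2-[4-(benzyloxy)-3-bromo-5-methoxyphenyl]ethanol, via alkylborane 4 (not isolated)
Conditions: 9-borabicyclo[3.3.1]nonane, THF, 0 °C to rt; then NaOH, H2O2, H2O, 0 °C to rt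
Reagents that add atoms: hydrogen peroxide, OO
Why: Hydroboration–oxidation, in which the bulky dialkylborane places boron on the terminal carbon of the styrene and alkaline peroxide replaces boron by OH to give the anti-Markovnikov primary alcohol.

Step 4
Reactants: 5 2-[4-(benzyloxy)-3-bromo-5-methoxyphenyl]ethanol
Product: 6 {2-[4-(benzyloxy)-3-bromo-5-methoxyphenyl]ethoxy}(tert-butyl)dimethylsilane
Conditions: TBSCl, imidazole, DMF, rt
Reagents that add atoms: tert-butyldimethylsilyl chloride, CC(C)(C)[Si](C)(C)Cl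
Why: Silylation of the primary alcohol gives a handle that should survive base, organozinc addition, methylenation, metathesis, ketene generation and peracid.

Step 5
Reactants: 6 {2-[4-(benzyloxy)-3-bromo-5-methoxyphenyl]ethoxy}(tert-butyl)dimethylsilane
Product: 7 {2-[4-(benzyloxy)-3-methoxy-5-(4,4,5,5-tetramethyl-1,3,2-dioxaborolan-2-yl)phenyl]ethoxy}(tert-butyl)dimethylsilane
Conditions: B2pin2, PdCl2[1,1'-bis(diphenylphosphino)ferrocene] (3 mol %), KOAc, 1,4-dioxane, 90 °C
Reagents that add atoms: bis(pinacolato)diboron, CC1(C)OB(OC1(C)C)B1OC(C)(C)C(C)(C)O1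
Why: Miyaura borylation, in which oxidative addition of the aryl bromide to zerovalent palladium, acetate-assisted transmetallation with the diboron reagent and reductive elimination give the aryl boronate and leave the silyl and benzyl ethers alone.

Step 6
Reactants: 7 the ring C pinacol boronate and 2 4-(benzyloxy)-3-bromo-5-methoxybenzaldehyde
Product: 8 4-(benzyloxy)-3-[2-(benzyloxy)-5-(2-{[tert-butyl(dimethyl)silyl]oxy}ethyl)-3-methoxyphenyl]-5-methoxybenzaldehyde (ArBC–CHO)
Conditions: Pd(OAc)2 (3 mol %), 2-dicyclohexylphosphino-2',6'-dimethoxybiphenyl (6 mol %), K3PO4, toluene/H2O, 80 °C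
Reagents that add atoms: none
Why: Suzuki–Miyaura cross-coupling joins the two 5-bromovanillin-derived halves at C5 of each ring; the electron-rich biarylphosphine copes with the two ortho benzyloxy groups, and a biaryl with only two ortho substituents has no configurationally stable axis.

Step 7
Reactants: 8 ArBC–CHO
Product: 9 (1S)-1-ArBC-prop-2-en-1-ol
Conditions: (CH2=CH)2Zn (1.5 equiv, prepared beforehand, salt-free), (2S)-3-exo-morpholinoisoborneol (10 mol %), toluene, −20 to 0 °C; aq NH4Cl
Reagents that add atoms: divinylzinc, C=C[Zn]C=C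
Why: Catalytic enantioselective addition of a vinylzinc reagent to an aromatic aldehyde, in which the chiral zinc amino alkoxide should deliver the vinyl group to the Si face and set the (S) carbinol centre that becomes C2 of oxolane 1 (to be confirmed by Mosher ester analysis).

Step 8
Reactants: 9 (1S)-1-ArBC-prop-2-en-1-ol and 10 benzyl bromoacetate
Product: 11 benzyl {[(1S)-1-ArBC-prop-2-en-1-yl]oxy}acetate
Conditions: NaH, Bu4NI (cat.), THF, 0 °C to rt
Reagents that add atoms: none
Why: Williamson O-alkylation, in which the sodium alkoxide displaces bromide from the activated α-bromo ester at low temperature where ester exchange is slow, and the stereocentre is not involved.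

Step 9
Reactants: 11 benzyl {[(1S)-1-ArBC-prop-2-en-1-yl]oxy}acetate
Product: 12 (1S)-1-ArBC-prop-2-en-1-yl 2-(benzyloxy)prop-2-en-1-yl ether
Conditions: Cp2Ti(CH3)2 (2.5 equiv), toluene, 70 °C, dark; filtration through basic alumina
Reagents that add atoms: dimethyltitanocene, [CH3-].[CH3-].[Ti+4].c1cc[cH-]c1.c1cc[cH-]c1
Why: Petasis methylenation, in which Cp2Ti=CH2 formed on heating converts the ester C=O into C=CH2 through an oxatitanacyclobutane under neutral conditions, so the allylic stereocentre and the silyl ether are untouched (any titanium-mediated closure onto the vinyl group would give 13 itself).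

Step 10
Reactants: 12 (1S)-1-ArBC-prop-2-en-1-yl 2-(benzyloxy)prop-2-en-1-yl ether
Product: 13 (2S)-2-ArBC-4-(benzyloxy)-2,5-dihydrofuran
Conditions: second-generation Grubbs catalyst (5 mol %), 1,4-benzoquinone (10 mol %), toluene, 60 °C
Reagents that add atoms: none
Why: Ring-closing olefin metathesis, in which the ruthenium carbene loads on the monosubstituted vinyl group and closes onto the 1,1-disubstituted enol ether with loss of ethene to form the five-membered cyclic enol ether; benzoquinone suppresses hydride-mediated double-bond migration that would erase C2.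

Step 11
Reactants: 14 homovanillic acid
Product: 15 [4-(benzyloxy)-3-methoxyphenyl]acetic acid
Conditions: BnBr (1.1 equiv), NaOH (2.5 equiv), EtOH/H2O, reflux; then aq HCl
Reagents that add atoms: benzyl bromide, BrCc1ccccc1
Why: Williamson benzylation of the phenoxide in aqueous base, where the carboxylate is a poor nucleophile and any benzyl ester formed is saponified in the same pot.

Step 12
Reactants: 15 [4-(benzyloxy)-3-methoxyphenyl]acetic acid
Product: 16 [4-(benzyloxy)-3-methoxyphenyl]acetyl chloride
Conditions: (COCl)2, N,N-dimethylformamide (cat.), CH2Cl2, 0 °C to rt; evaporation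
Reagents that add atoms: oxalyl chloride, O=C(Cl)C(Cl)=O
Why: Acid chloride formation through the Vilsmeier-type chloroiminium species, with only gaseous by-products so that the crude chloride can be used directly.

Step 13
Reactants: 13 (2S)-2-ArBC-4-(benzyloxy)-2,5-dihydrofuran and 16 [4-(benzyloxy)-3-methoxyphenyl]acetyl chloride
Product: 18 (1S,4S,5R)-1-(benzyloxy)-7-Ar-4-ArBC-3-oxabicyclo[3.2.0]heptan-6-one (cis-fused; both C7 epimers), via arylketene 17 (not isolated)
Conditions: Et3N (4 equiv), toluene, 80 °C, 16 (3 equiv) added over 8 h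
Reagents that add atoms: none
Why: Triethylamine removes HCl from 16 to give arylketene 17, whose electrophilic central carbon is attacked by the nucleophilic C3 of the enol ether while the ketene terminus bonds to the oxygen-bearing C4, in a thermal ketene–enol ether [2+2] cycloaddition of the kind that gives 3-alkoxycyclobutanones. The four-membered ring is closed by these two C–C bonds, C3–C(carbonyl) leading and C4–C(benzylic) following; if the process is stepwise, the second bond forms by 4-exo-trig attack of the enolate carbon on the C4 oxocarbenium ion. Both bonds are made on one face of the ring olefin, so the ring fusion must be cis, and that face should be the one opposite the C2 aryl group, which flanks the first-formed bond; this sets C3 (carbonyl carbon anti to the aryl, H syn) and C4 (benzylic carbon anti, benzyloxy syn) from the single C2 stereocentre. The benzylic carbon C7 is not controlled and need not be. The step needs regioselectivity (carbonyl carbon to C3), which the polarisation of the enol ether supplies, and anti facial selectivity, which the C2 aryl supplies; slow addition of an excess of 16 keeps the ketene concentration low and limits its dimerisation.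

Step 14
Reactants: 18 the cis-fused cyclobutanone
Product: 19 (3aS,6S,6aR)-3a-(benzyloxy)-3-Ar-6-ArBC-tetrahydro-1H,3H-furo[3,4-c]furan-1-one (both C3 epimers)
Conditions: mCPBA, NaHCO3, CH2Cl2, 0 °C
Reagents that add atoms: mCPBA, OOC(=O)c1cccc(Cl)c1
Why: Baeyer–Villiger oxidation, in which the strained cyclobutanone adds the peracid readily and the electron-rich benzylic carbon should migrate in preference to the ring-fusion carbon (which carries two β-oxygen substituents), placing oxygen between the carbonyl and the benzylic carbon.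

Step 15
Reactants: 19 the silyl-protected lactone
Product: 20 lactone 19 with ring C carrying CH2CH2OH in place of the silyloxyethyl group
Conditions: Bu4NF, AcOH (1:1), THF, 0 °C to rt
Reagents that add atoms: none
Why: Fluoride-mediated desilylation driven by the strong Si–F bond, buffered with acetic acid so that the lactone is neither opened nor enolised.

Step 16
Reactants: 20 the primary alcohol
Product: 22 lactone 19 with ring C carrying CH2CO2H, via arylacetaldehyde 21 (not isolated)
Conditions: 2,2,6,6-tetramethylpiperidin-1-oxyl (20 mol %), PhI(OAc)2 (2.5 equiv), MeCN/H2O, rt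
Reagents that add atoms: water, O
Why: Nitroxyl-catalysed oxidation, in which the oxoammonium ion regenerated by PhI(OAc)2 oxidises the primary alcohol to aldehyde 21, whose hydrate is oxidised on to the acid, under conditions that spare benzyl ethers, the lactone and the electron-rich arenes.

Step 17
Reactants: 23 4-(benzyloxy)-3-methoxybenzaldehyde (O-benzylvanillin)
Product: 24 (1S)-1-[4-(benzyloxy)-3-methoxyphenyl]prop-2-en-1-ol
Conditions: (CH2=CH)2Zn (1.5 equiv, prepared beforehand, salt-free), (2S)-3-exo-morpholinoisoborneol (10 mol %), toluene, −20 to 0 °C; aq NH4Cl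
Reagents that add atoms: divinylzinc, C=C[Zn]C=C
Why: The same amino alcohol-catalysed enantioselective vinylzinc addition as in step 7, expected to give the (S) carbinol that becomes C2 of oxolane 2.

Step 18
Reactants: 24 (1S)-1-[4-(benzyloxy)-3-methoxyphenyl]prop-2-en-1-ol and 10 benzyl bromoacetate
Product: 25 benzyl ({(1S)-1-[4-(benzyloxy)-3-methoxyphenyl]prop-2-en-1-yl}oxy)acetate
Conditions: NaH, Bu4NI (cat.), THF, 0 °C to rt
Reagents that add atoms: none
Why: Williamson O-alkylation of the sodium alkoxide with the α-bromo ester, as in step 8, without change at the stereocentre.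

Step 19
Reactants: 25 benzyl ({(1S)-1-[4-(benzyloxy)-3-methoxyphenyl]prop-2-en-1-yl}oxy)acetate
Product: 26 (1S)-1-[4-(benzyloxy)-3-methoxyphenyl]prop-2-en-1-yl 2-(benzyloxy)prop-2-en-1-yl ether
Conditions: Cp2Ti(CH3)2 (2.5 equiv), toluene, 70 °C, dark; filtration through basic alumina
Reagents that add atoms: dimethyltitanocene, [CH3-].[CH3-].[Ti+4].c1cc[cH-]c1.c1cc[cH-]c1
Why: Petasis methylenation of the ester carbonyl under neutral conditions, as in step 9.

Step 20
Reactants: 26 the allyl 2-(benzyloxy)allyl ether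
Product: 27 (2S)-4-(benzyloxy)-2-[4-(benzyloxy)-3-methoxyphenyl]-2,5-dihydrofuran
Conditions: second-generation Grubbs catalyst (5 mol %), 1,4-benzoquinone (10 mol %), toluene, 60 °C
Reagents that add atoms: none
Why: Ring-closing olefin metathesis onto the 1,1-disubstituted enol ether with loss of ethene, as in step 10.

Step 21
Reactants: 22 the ring C arylacetic acid and 27 (2S)-4-(benzyloxy)-2-[4-(benzyloxy)-3-methoxyphenyl]-2,5-dihydrofuran
Product: 30 lactone of unit 1 as in 19 with ring C bonded to C7 of a (1S,4S,5R)-1-(benzyloxy)-4-Ar-3-oxabicyclo[3.2.0]heptan-6-one (cis-fused; both C7 epimers), via acid chloride 28 (not isolated), via arylketene 29 (not isolated)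
Conditions: (COCl)2, N,N-dimethylformamide (cat.), CH2Cl2, 0 °C to rt, evaporation; then added over 8 h to 27 (4 equiv), Et3N (3 equiv), toluene, 80 °C
Reagents that add atoms: none
Why: The ketene–enol ether [2+2] cycloaddition of step 13 on the second pairing, in which ketene 29 generated slowly in an excess of enol ether 27 should add with its carbonyl carbon to C3 and both new bonds anti to the C2 aryl of 27, setting C3 and C4 of oxolane 2 and leaving the benzylic carbon uncontrolled.

Step 22
Reactants: 30 the lactone–cyclobutanone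
Product: 31 bis-lactone in which both units are (3aS,6S,6aR)-3a-(benzyloxy)-tetrahydro-1H,3H-furo[3,4-c]furan-1-ones (unit 1: C3 ring A aryl and C6 ring B; unit 2: C3 ring C and C6 ring D aryl)
Conditions: mCPBA, NaHCO3, CH2Cl2, 0 °C
Reagents that add atoms: mCPBA, OOC(=O)c1cccc(Cl)c1
Why: Baeyer–Villiger oxidation with migration of the electron-rich benzylic carbon, as in step 14, while the first lactone is inert to the buffered peracid.

Step 23
Reactants: 31 the hexabenzyl bis-lactone
Product: 32 diacid in which each oxolane is (2S,3R,4S)-2-aryl-4-(arylmethyl)-4-hydroxyoxolane-3-carboxylic acid and all phenols are free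
Conditions: H2 (1 atm), 10% Pd/C, EtOAc/EtOH, rt, followed by LC–MS
Reagents that add atoms: none
Why: Catalytic hydrogenolysis, in which the six benzyl ethers are cleaved to toluene and each γ-aryl lactone is opened at its benzylic C–O(acyl) bond, a benzyl ester-type bond expected to cleave faster than the benzylic C2–O ether bond of the oxolanes, so each benzylic carbon becomes CH2 and each C3 carries CO2H with no oxolane stereocentre touched.

Step 24
Reactants: 32 the diacid
Product: 33 target CNP0269573.1 (each oxolane 2S,3R,4S with C2 aryl, C3 CH2OH, C4 OH and arylmethyl)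
Conditions: BH3·THF (excess), THF, 0 °C to rt; MeOH quench and co-evaporation
Reagents that add atoms: none
Why: Borane reduction of carboxylic acids through acyloxyboranes, which is much faster than any reaction with the ethers, phenols or tertiary alcohols, converts both CO2H groups into CH2OH without change at C3, and methanolysis frees the product from borate esters.

## Compound list

1 | 5-bromovanillin (3-bromo-4-hydroxy-5-methoxybenzaldehyde) | COc1cc(C=O)cc(Br)c1O | starting material
2 | 4-(benzyloxy)-3-bromo-5-methoxybenzaldehyde | COc1cc(C=O)cc(Br)c1OCc1ccccc1 | intermediate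
3 | 2-(benzyloxy)-1-bromo-5-ethenyl-3-methoxybenzene | COc1cc(C=C)cc(Br)c1OCc1ccccc1 | intermediate
4 | 9-{2-[4-(benzyloxy)-3-bromo-5-methoxyphenyl]ethyl}-9-borabicyclo[3.3.1]nonane | COc1cc(CCB2C3CCCC2CCC3)cc(Br)c1OCc1ccccc1 | intermediate (not isolated)
5 | 2-[4-(benzyloxy)-3-bromo-5-methoxyphenyl]ethanol | COc1cc(CCO)cc(Br)c1OCc1ccccc1 | intermediate
6 | {2-[4-(benzyloxy)-3-bromo-5-methoxyphenyl]ethoxy}(tert-butyl)dimethylsilane | COc1cc(CCO[Si](C)(C)C(C)(C)C)cc(Br)c1OCc1ccccc1 | intermediate
7 | {2-[4-(benzyloxy)-3-methoxy-5-(4,4,5,5-tetramethyl-1,3,2-dioxaborolan-2-yl)phenyl]ethoxy}(tert-butyl)dimethylsilane | COc1cc(CCO[Si](C)(C)C(C)(C)C)cc(B2OC(C)(C)C(C)(C)O2)c1OCc1ccccc1 | intermediate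
8 | 4-(benzyloxy)-3-[2-(benzyloxy)-5-(2-{[tert-butyl(dimethyl)silyl]oxy}ethyl)-3-methoxyphenyl]-5-methoxybenzaldehyde | O=Cc1cc(OC)c(OCc2ccccc2)c(-c3cc(CCO[Si](C)(C)C(C)(C)C)cc(OC)c3OCc2ccccc2)c1 | intermediate
9 | (1S)-1-ArBC-prop-2-en-1-ol | C=C[C@@H](c1cc(OC)c(OCc2ccccc2)c(-c3cc(CCO[Si](C)(C)C(C)(C)C)cc(OC)c3OCc2ccccc2)c1)O | intermediate
10 | benzyl bromoacetate | BrCC(=O)OCc1ccccc1 | starting material
11 | benzyl {[(1S)-1-ArBC-prop-2-en-1-yl]oxy}acetate | C=C[C@@H](c1cc(OC)c(OCc2ccccc2)c(-c3cc(CCO[Si](C)(C)C(C)(C)C)cc(OC)c3OCc2ccccc2)c1)OCC(=O)OCc1ccccc1 | intermediate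
12 | (1S)-1-ArBC-prop-2-en-1-yl 2-(benzyloxy)prop-2-en-1-yl ether | C=C[C@@H](c1cc(OC)c(OCc2ccccc2)c(-c3cc(CCO[Si](C)(C)C(C)(C)C)cc(OC)c3OCc2ccccc2)c1)OCC(=C)OCc1ccccc1 | intermediate
13 | (2S)-2-ArBC-4-(benzyloxy)-2,5-dihydrofuran | C1(OCc2ccccc2)=C[C@@H](c3cc(OC)c(OCc5ccccc5)c(-c4cc(CCO[Si](C)(C)C(C)(C)C)cc(OC)c4OCc6ccccc6)c3)OC1 | intermediate
14 | homovanillic acid | COc1cc(CC(=O)O)ccc1O | starting material
15 | [4-(benzyloxy)-3-methoxyphenyl]acetic acid | COc1cc(CC(=O)O)ccc1OCc1ccccc1 | intermediate
16 | [4-(benzyloxy)-3-methoxyphenyl]acetyl chloride | COc1cc(CC(Cl)=O)ccc1OCc2ccccc2 | intermediate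
17 | [4-(benzyloxy)-3-methoxyphenyl]ketene | COc1cc(C=C=O)ccc1OCc1ccccc1 | intermediate (not isolated)
18 | (1S,4S,5R)-1-(benzyloxy)-7-Ar-4-ArBC-3-oxabicyclo[3.2.0]heptan-6-one, C7 epimers | COc1cc(C8[C@@]2(OCc7ccccc7)CO[C@H](c3cc(OC)c(OCc7ccccc7)c(-c4cc(CCO[Si](C)(C)C(C)(C)C)cc(OC)c4OCc7ccccc7)c3)[C@H]2C8=O)ccc1OCc1ccccc1 | intermediate
19 | (3aS,6S,6aR)-3a-(benzyloxy)-3-Ar-6-ArBC-tetrahydro-1H,3H-furo[3,4-c]furan-1-one, C3 epimers | COc1cc(C8[C@@]2(OCc7ccccc7)CO[C@H](c3cc(OC)c(OCc7ccccc7)c(-c4cc(CCO[Si](C)(C)C(C)(C)C)cc(OC)c4OCc7ccccc7)c3)[C@H]2C(=O)O8)ccc1OCc1ccccc1 | intermediate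
20 | lactone 19 with ring C carrying 2-hydroxyethyl | COc1cc(C8[C@@]2(OCc7ccccc7)CO[C@H](c3cc(OC)c(OCc7ccccc7)c(-c4cc(CCO)cc(OC)c4OCc7ccccc7)c3)[C@H]2C(=O)O8)ccc1OCc1ccccc1 | intermediate
21 | lactone 19 with ring C carrying 2-oxoethyl | COc1cc(C8[C@@]2(OCc7ccccc7)CO[C@H](c3cc(OC)c(OCc7ccccc7)c(-c4cc(CC=O)cc(OC)c4OCc7ccccc7)c3)[C@H]2C(=O)O8)ccc1OCc1ccccc1 | intermediate (not isolated)
22 | lactone 19 with ring C carrying carboxymethyl | COc1cc(C8[C@@]2(OCc7ccccc7)CO[C@H](c3cc(OC)c(OCc7ccccc7)c(-c4cc(CC(=O)O)cc(OC)c4OCc7ccccc7)c3)[C@H]2C(=O)O8)ccc1OCc1ccccc1 | intermediate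
23 | 4-(benzyloxy)-3-methoxybenzaldehyde (O-benzylvanillin) | COc1cc(C=O)ccc1OCc1ccccc1 | starting material
24 | (1S)-1-[4-(benzyloxy)-3-methoxyphenyl]prop-2-en-1-ol | C=C[C@@H](c1ccc(OCc2ccccc2)c(OC)c1)O | intermediate
25 | benzyl ({(1S)-1-[4-(benzyloxy)-3-methoxyphenyl]prop-2-en-1-yl}oxy)acetate | C=C[C@@H](c1ccc(OCc2ccccc2)c(OC)c1)OCC(=O)OCc1ccccc1 | intermediate
26 | (1S)-1-[4-(benzyloxy)-3-methoxyphenyl]prop-2-en-1-yl 2-(benzyloxy)prop-2-en-1-yl ether | C=C[C@@H](c1ccc(OCc2ccccc2)c(OC)c1)OCC(=C)OCc1ccccc1 | intermediate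
27 | (2S)-4-(benzyloxy)-2-[4-(benzyloxy)-3-methoxyphenyl]-2,5-dihydrofuran | C1(OCc2ccccc2)=C[C@@H](c3ccc(OCc4ccccc4)c(OC)c3)OC1 | intermediate
28 | lactone 19 with ring C carrying 2-chloro-2-oxoethyl (acid chloride) | COc1cc(C8[C@@]2(OCc7ccccc7)CO[C@H](c3cc(OC)c(OCc7ccccc7)c(-c4cc(CC(Cl)=O)cc(OC)c4OCc7ccccc7)c3)[C@H]2C(=O)O8)ccc1OCc1ccccc1 | intermediate (not isolated)
29 | lactone 19 with ring C carrying 2-oxoethenyl (arylketene) | COc1cc(C8[C@@]2(OCc7ccccc7)CO[C@H](c3cc(OC)c(OCc7ccccc7)c(-c4cc(C=C=O)cc(OC)c4OCc7ccccc7)c3)[C@H]2C(=O)O8)ccc1OCc1ccccc1 | intermediate (not isolated)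
30 | unit 1 lactone (3aS,6S,6aR) with ring C on C7 of a (1S,4S,5R)-1-(benzyloxy)-4-Ar-3-oxabicyclo[3.2.0]heptan-6-one | COc1cc(C8[C@@]2(OCc7ccccc7)CO[C@H](c3cc(OC)c(OCc7ccccc7)c(-c4cc(C9[C@@]5(OCc7ccccc7)CO[C@H](c6ccc(OCc7ccccc7)c(OC)c6)[C@H]5C9=O)cc(OC)c4OCc7ccccc7)c3)[C@H]2C(=O)O8)ccc1OCc1ccccc1 | intermediate
31 | hexabenzyl bis-lactone, both units (3aS,6S,6aR) | COc1cc(C8[C@@]2(OCc7ccccc7)CO[C@H](c3cc(OC)c(OCc7ccccc7)c(-c4cc(C9[C@@]5(OCc7ccccc7)CO[C@H](c6ccc(OCc7ccccc7)c(OC)c6)[C@H]5C(=O)O9)cc(OC)c4OCc7ccccc7)c3)[C@H]2C(=O)O8)ccc1OCc1ccccc1 | intermediate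
32 | diacid, each oxolane (2S,3R,4S)-2-aryl-4-(arylmethyl)-4-hydroxyoxolane-3-carboxylic acid | COc1cc(C[C@@]2(O)CO[C@H](c3cc(OC)c(O)c(-c4cc(C[C@@]5(O)CO[C@H](c6ccc(O)c(OC)c6)[C@H]5C(=O)O)cc(OC)c4O)c3)[C@H]2C(=O)O)ccc1O | intermediate
33 | CNP0269573.1, each oxolane (2S,3R,4S) with C2 aryl, C3 CH2OH, C4 OH and arylmethyl | COc1cc(C[C@@]2(O)CO[C@H](c3cc(OC)c(O)c(-c4cc(C[C@@]5(O)CO[C@H](c6ccc(O)c(OC)c6)[C@H]5CO)cc(OC)c4O)c3)[C@H]2CO)ccc1O | target

## Step count and risks

Total steps: 24. Longest linear sequence: 18 steps (steps 1–10, 13–16 and 21–24, from 5-bromovanillin 1).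

**Step 13 (key step).**
- What may go wrong: the monosubstituted ketene may be consumed by amine-promoted self-condensation faster than it adds to the trisubstituted enol ether. Alternatively, the dipolar intermediate may lose a proton to give a C3-acylated enol ether instead of closing onto the hindered C4.
- Fallback (sets out from 13, comes back at 18): an α-chlorine is added to the ketene as an activating group. Commercial 4-hydroxy-3-methoxymandelic acid is O-benzylated (BnBr, aq NaOH, EtOH) to [4-(benzyloxy)-3-methoxyphenyl](hydroxy)acetic acid F1. SOCl2 with catalytic N,N-dimethylformamide at reflux should convert this into chloro[4-(benzyloxy)-3-methoxyphenyl]acetyl chloride F2. With Et3N in hexane/toluene at rt, F2 gives the aryl(chloro)ketene F3, a more electrophilic disubstituted ketene of a class known to add to enol ethers. It should add to 13 with the same regio- and facial sense to give the 7-chloro cyclobutanone F4. Radical dechlorination (Bu3SnH, azobisisobutyronitrile, benzene, 80 °C) then gives 18.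

**Step 21.**
- What may go wrong: the same competition between cycloaddition and ketene self-condensation, now with the ketene on the valuable component, which cannot be used in excess.
- Fallback (sets out from 20, comes back at 30): direct halogenation of the acid chloride would also chlorinate the electron-rich rings, so the chlorine is introduced at the aldehyde stage. Dess–Martin periodinane (NaHCO3, CH2Cl2) gives aldehyde 21, here isolated. N-Chlorosuccinimide with DL-proline (10 mol %) in CH2Cl2 at 0 °C chlorinates it through the enamine to the α-chloro aldehyde F5. Pinnick oxidation (NaClO2, NaH2PO4, 2-methyl-2-butene, tBuOH/H2O) gives the α-chloro acid F6. (COCl)2 with catalytic N,N-dimethylformamide gives the α-chloro acid chloride F7. Et3N in the presence of 27 (3 equiv) generates the aryl(chloro)ketene F8, which should be trapped as the 7-chloro cyclobutanone F9. Bu3SnH with azobisisobutyronitrile then gives 30.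

**Step 23.**
- What may go wrong: opening of each lactone at its benzylic carbon, which sits next to the quaternary C4, may be slow enough that reductive cleavage of the oxolane C2–O bonds (benzylic ethers of electron-rich aryls) sets in first and leads to ring-opened over-reduction products.
- Fallback (sets out from 31, comes back at 32): the lactone is cut by a non-catalytic, phenol-triggered reduction. A brief hydrogenolysis (H2 at 1 atm, 10% Pd/C, EtOAc), stopped as soon as the benzyl ethers are gone, gives the hexahydroxy bis-lactone F10. NaBH4 with K2CO3 in EtOH/H2O at rt should then open each lactone: the para-phenoxide of ring A or ring C expels the benzylic carboxylate to form a p-quinone methide (written with both units opened as the bis(quinone methide) diacid F11), and borohydride reduces it by 1,6-hydride addition to the arylmethyl group. The oxolane C2–O bonds would have to leave as alkoxides and should not ionise under these conditions.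

## Further compounds

F1 | step 13 | [4-(benzyloxy)-3-methoxyphenyl](hydroxy)acetic acid | COc1cc(C(O)C(=O)O)ccc1OCc1ccccc1
F2 | step 13 | chloro[4-(benzyloxy)-3-methoxyphenyl]acetyl chloride | COc1cc(C(Cl)C(Cl)=O)ccc1OCc1ccccc1
F3 | step 13 | [4-(benzyloxy)-3-methoxyphenyl](chloro)ketene (not isolated) | COc1cc(C(Cl)=C=O)ccc1OCc1ccccc1
F4 | step 13 | 7-chloro derivative of cyclobutanone 18 | COc1cc(C8(Cl)[C@@]2(OCc7ccccc7)CO[C@H](c3cc(OC)c(OCc7ccccc7)c(-c4cc(CCO[Si](C)(C)C(C)(C)C)cc(OC)c4OCc7ccccc7)c3)[C@H]2C8=O)ccc1OCc1ccccc1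
F5 | step 21 | lactone 19 with ring C carrying 1-chloro-2-oxoethyl | COc1cc(C8[C@@]2(OCc7ccccc7)CO[C@H](c3cc(OC)c(OCc7ccccc7)c(-c4cc(C(Cl)C=O)cc(OC)c4OCc7ccccc7)c3)[C@H]2C(=O)O8)ccc1OCc1ccccc1
F6 | step 21 | lactone 19 with ring C carrying carboxy(chloro)methyl | COc1cc(C8[C@@]2(OCc7ccccc7)CO[C@H](c3cc(OC)c(OCc7ccccc7)c(-c4cc(C(Cl)C(=O)O)cc(OC)c4OCc7ccccc7)c3)[C@H]2C(=O)O8)ccc1OCc1ccccc1
F7 | step 21 | lactone 19 with ring C carrying 1,2-dichloro-2-oxoethyl | COc1cc(C8[C@@]2(OCc7ccccc7)CO[C@H](c3cc(OC)c(OCc7ccccc7)c(-c4cc(C(Cl)C(Cl)=O)cc(OC)c4OCc7ccccc7)c3)[C@H]2C(=O)O8)ccc1OCc1ccccc1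
F8 | step 21 | lactone 19 with ring C carrying 1-chloro-2-oxoethenyl (not isolated) | COc1cc(C8[C@@]2(OCc7ccccc7)CO[C@H](c3cc(OC)c(OCc7ccccc7)c(-c4cc(C(Cl)=C=O)cc(OC)c4OCc7ccccc7)c3)[C@H]2C(=O)O8)ccc1OCc1ccccc1
F9 | step 21 | 7-chloro derivative of cyclobutanone 30 | COc1cc(C8[C@@]2(OCc7ccccc7)CO[C@H](c3cc(OC)c(OCc7ccccc7)c(-c4cc(C9(Cl)[C@@]5(OCc7ccccc7)CO[C@H](c6ccc(OCc7ccccc7)c(OC)c6)[C@H]5C9=O)cc(OC)c4OCc7ccccc7)c3)[C@H]2C(=O)O8)ccc1OCc1ccccc1
F10 | step 23 | hexahydroxy bis-lactone (31 without its six benzyl groups) | COc1cc(C8[C@@]2(O)CO[C@H](c3cc(OC)c(O)c(-c4cc(C9[C@@]5(O)CO[C@H](c6ccc(O)c(OC)c6)[C@H]5C(=O)O9)cc(OC)c4O)c3)[C@H]2C(=O)O8)ccc1O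
F11 | step 23 | bis(p-quinone methide) diacid (transient, written with both units opened) | COC1=CC(=C[C@@]2(O)CO[C@H](c3cc(OC)c(O)c(C4=CC(=C[C@@]5(O)CO[C@H](c6ccc(O)c(OC)c6)[C@H]5C(=O)O)C=C(OC)C4=O)c3)[C@H]2C(=O)O)C=CC1=O
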